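**Retrosynthetic overview**
1. The target is opened at ring bond C1–C6 (target numbering: C1 = C(CH3)(bromovinyl), C2 = CHBr, C3 = CH2, C4 = CHCl, C5 = C(CH3)Cl, C6 = CH2). A bromonium/chloride cation–olefin cyclization of an acyclic (6R)-allylic chloride closes the only ring last and sets C1, C2 and C5 from the C4 stereocenter.
2. The allylic chloride comes from the (S)-allylic alcohol by invertive chlorination.
3. The (S)-alcohol comes from vinyl-B(pin), isopropenylmagnesium bromide and (1Z,3E)-4-bromo-1-iodo-2-methylbuta-1,3-diene by an enantioselective three-component conjunctive cross-coupling, which makes ring bonds C2–C3 and C4–C5 at once.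
4. Enabling feature: the C3H2–C4HCl unit of the ring lies between C2 (an alkenyl carbon before cyclization) and C5 (an isopropenyl carbon before cyclization), so it maps onto the two carbons of vinyl-B(pin); the cyclohexane is a folded 1,5-diene.
5. The dienyl iodide comes from propargyl alcohol (carbomagnesiation/iodination, oxidation, Takai olefination).

Key step: step 4

Assumption: the sense of induction of MandyPhos is taken from aryl migrations; if it is reversed for isopropenyl migration, the (Sp,Sp) ligand is used instead.

Step 1
Reactants: 1 propargyl alcohol (prop-2-yn-1-ol); 2 methylmagnesium bromide (CH3MgBr)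
Product: 4 (Z)-3-iodo-2-methylprop-2-en-1-ol, via alkenylmagnesium alkoxide 3 (not isolated)
Conditions: CH3MgBr (2.5 equiv), CuI (10 mol %), THF, −10 °C → rt; then I2, −78 → 0 °C
Reagents that add atoms: iodine, II
Why: Copper-catalysed anti-carbomagnesiation of the propargylic alkoxide (methyl to the internal carbon, magnesium chelated by the alkoxide) followed by iodinolysis with retention should give the (Z)-iodoalkene, a well-precedented entry to this building block.

Step 2
Reactants: 4 (Z)-3-iodo-2-methylprop-2-en-1-ol
Product: 5 (Z)-3-iodo-2-methylprop-2-enal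
Conditions: activated MnO2 (excess), CH2Cl2, rt, dark; used at once
Reagents that add atoms: none
Why: Allylic oxidation with MnO2 is neutral and mild, so the configurationally labile (Z)-β-iodo enal should form without isomerisation.

Step 3
Reactants: 5 (Z)-3-iodo-2-methylprop-2-enal; 6 bromoform (CHBr3)
Product: 7 (1Z,3E)-4-bromo-1-iodo-2-methylbuta-1,3-diene
Conditions: CrBr2 (6 equiv), CHBr3 (2 equiv), THF, 0 °C → rt, dark
Reagents that add atoms: none
Why: Takai olefination: the geminal dichromium species from CHBr3 and divalent chromium adds to the aldehyde and eliminates to the (E)-bromoalkene, the alkenyl iodide being inert without nickel, and CrBr2 avoids chloride scrambling into the new vinyl halide.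

Step 4
Reactants: 8 isopropenylmagnesium bromide (CH2=C(CH3)MgBr); 9 vinylboronic acid pinacol ester; 7 (1Z,3E)-4-bromo-1-iodo-2-methylbuta-1,3-diene
Product: 12 (3S,5Z,7E)-8-bromo-2,6-dimethylocta-1,5,7-trien-3-ol, via borate complex 10 (not isolated), via allylic boronate 11 (not isolated)
Conditions: 9 + 8, THF, 0 °C → rt; NaOSO2CF3 (2 equiv), Pd(OAc)2 (2 mol %), (Rp,Rp)-MandyPhos (C52H50FeN2P2, 2.4 mol %), 7 (1.2 equiv), THF, 40 °C; then 3 M NaOH, 30 % H2O2, 0 °C
Reagents that add atoms: hydrogen peroxide, OO
Why: Conjunctive cross-coupling of a bis(alkenyl)borate: zerovalent palladium inserts into the C–I bond of 7 (faster than into C–Br), the cationic alkenylpalladium species binds the unsubstituted vinyl group of 10 and triggers a 1,2-shift of the isopropenyl group from boron to the α-carbon, and reductive elimination joins the CH2 carbon to the dienyl group, so the two carbons of vinyl-B(pin) receive both new C–C bonds (future ring bonds C2–C3 and C4–C5). The closest known reaction is the palladium/MandyPhos-catalysed enantioselective conjunctive coupling of nonsymmetric bis(alkenyl)borates with C(sp2) halides in the presence of NaOSO2CF3, which gives α-chiral allylic boronates. No ring is closed here; the step assembles the whole C10 chain from three pieces. The boron-bearing stereocenter is set by catalyst control (the chiral bisphosphine differentiates the faces of the palladium-bound vinyl group), and B–O oxidation proceeds with retention. The step needs the vinyl group to be the acceptor and the isopropenyl group to migrate, which the less hindered, better π-binding vinyl group should secure; it also needs retention of the (Z)-geometry of 7 and no coupling at the alkenyl bromide, secured by stereoretentive elementary steps, a slight excess of 7 and mild temperature.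

Step 5
Reactants: 12 (3S,5Z,7E)-8-bromo-2,6-dimethylocta-1,5,7-trien-3-ol
Product: 13 (1E,3Z,6R)-1-bromo-6-chloro-3,7-dimethylocta-1,3,7-triene
Conditions: PPh3, hexachloroacetone, CH2Cl2, −20 → 0 °C
Reagents that add atoms: hexachloroacetone, ClC(Cl)(Cl)C(=O)C(Cl)(Cl)Cl
Why: Appel-type chlorination: chloride displaces the alkoxyphosphonium ion in an SN2 process with inversion and, under these fast and mild conditions, without allylic transposition, turning the (S)-alcohol into the (R)-chloride.

Step 6
Reactants: 13 (1E,3Z,6R)-1-bromo-6-chloro-3,7-dimethylocta-1,3,7-triene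
Product: 15 (1S,2S,4R,5S)-2-bromo-1-[(E)-2-bromoethenyl]-4,5-dichloro-1,5-dimethylcyclohexane, via tertiary cyclohexyl cation 14 (not isolated)
Conditions: TBCO (2,4,4,6-tetrabromocyclohexa-2,5-dien-1-one, 1.1 equiv), MeNO2, 0 °C; then HCl (4 M in 1,4-dioxane), CH2Cl2, −20 → 0 °C
Reagents that add atoms: 2,4,4,6-tetrabromocyclohexa-2,5-dien-1-one, O=C1C(Br)=CC(Br)(Br)C=C1Br; hydrogen chloride, Cl
Why: Proposed new method: TBCO transfers Br+ to C4 of the trisubstituted C3=C4 bond of the bromodiene (the isopropenyl bond is deactivated by the allylic chlorine), the isopropenyl CH2 attacks C3 anti to bromine through a six-membered chair (6-endo cation–olefin closure of the only ring), and the tertiary cation 14, or any alkene it gives by proton loss, is converted by HCl into the tertiary chloride; the closest known reactions are TBCO-induced bromocyclizations of geranyl-type 1,5-dienes and Markovnikov hydrochlorination; bromine should end equatorial and trans to the new C–C bond, the (Z)-geometry should place the bromovinyl group axial and cis to bromine, the existing C–Cl bond is expected to sit equatorial (in the nodal plane of the attacking π bond, where its inductive drag is smallest) and so relay the catalyst-set centre to the two new ones, and chloride should enter axially to give the epimer with both methyl groups equatorial.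

**Compound list**
1 | propargyl alcohol | C#CCO | starting material
2 | methylmagnesium bromide, CH3MgBr | C[Mg]Br | starting material
3 | bromomagnesium (Z)-3-(bromomagnesio)-2-methylprop-2-en-1-olate, BrMgCH=C(CH3)CH2OMgBr | Br[Mg]/C=C(/C)CO[Mg]Br | intermediate
4 | (Z)-3-iodo-2-methylprop-2-en-1-ol | I/C=C(/C)CO | intermediate
5 | (Z)-3-iodo-2-methylprop-2-enal | I/C=C(/C)C=O | intermediate
6 | bromoform | BrC(Br)Br | starting material
7 | (1Z,3E)-4-bromo-1-iodo-2-methylbuta-1,3-diene (iodine cis to the bromovinyl group) | I/C=C(C)\C=C\Br | intermediate
8 | isopropenylmagnesium bromide, CH2=C(CH3)MgBr | C=C(C)[Mg]Br | starting material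
9 | vinylboronic acid pinacol ester | C=CB1OC(C)(C)C(C)(C)O1 | starting material
10 | bromomagnesium isopropenyl(vinyl)borate of pinacol, [CH2=C(CH3)](CH2=CH)B(O2C6H12)MgBr | C=C(C)[B-]1(C=C)OC(C)(C)C(C)(C)O1.[Mg+]Br | intermediate
11 | 2-[(3S,5Z,7E)-8-bromo-2,6-dimethylocta-1,5,7-trien-3-yl]-4,4,5,5-tetramethyl-1,3,2-dioxaborolane | C=C(C)[C@@H](B1OC(C)(C)C(C)(C)O1)C/C=C(C)\C=C\Br | intermediate
12 | (3S,5Z,7E)-8-bromo-2,6-dimethylocta-1,5,7-trien-3-ol | C=C(C)[C@@H](O)C/C=C(C)\C=C\Br | intermediate
13 | (1E,3Z,6R)-1-bromo-6-chloro-3,7-dimethylocta-1,3,7-triene | C=C(C)[C@H](Cl)C/C=C(C)\C=C\Br | intermediate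
14 | (2R,4S,5S)-4-bromo-5-[(E)-2-bromoethenyl]-2-chloro-1,5-dimethylcyclohexan-1-ylium (tertiary cation) | C[C+]1C[C@@](C)(/C=C/Br)[C@@H](Br)C[C@H]1Cl | intermediate
15 | (1S,2S,4R,5S)-2-bromo-1-[(E)-2-bromoethenyl]-4,5-dichloro-1,5-dimethylcyclohexane (both Cl, ring Br and bromovinyl on one face, both methyls on the other) | C[C@]1(Cl)C[C@@](C)(/C=C/Br)[C@@H](Br)C[C@H]1Cl | target

**Totals**
Total steps: 6. Longest linear sequence: 6 steps (from propargyl alcohol).

**Steps most likely to fail**

1. Step 6 (proposed new method). What may go wrong:
   - The chair may place the existing C–Cl bond axially (allylic 1,2-strain with the vinylic methyl), relaying the wrong relative configuration to C1/C2.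
   - An open allylic cation may erode the anti/(Z) stereospecificity or be intercepted in a 1,2- or 1,4-addition.
   - The tertiary cation may lose a proton toward the chlorinated carbon or take up chloride from the equatorial side.

   Fallback, built from documented reaction types, which changes the relay element and the way the last C–Cl bond is made. It sets out from 12. Acetylation (Ac2O, Et3N, DMAP) gives the allylic acetate F1. TBCO-induced cyclization follows, of the kind known for geranyl acetate; the neighbouring acetate can trap the cation as a dioxolanylium ion only from the axial site, so this sequence works with an axial preference. Opening of that ion at the tertiary carbon by chloride (Me3SiCl) should give the trans-chloro acetate F2. i-Bu2AlH at −78 °C frees the trans-chlorohydrin F3. Dess–Martin oxidation gives the α-chloro ketone F4. NaBH4 reduction anti to the axial chlorine gives the cis-chlorohydrin F5. Chlorination with retention (SOCl2, then catalytic TiCl4) returns to the route at 15.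

2. Step 4. What may go wrong: migration of the wrong alkenyl group or direct Suzuki-type transfer, oxidative addition into the alkenyl bromide of 7 or of the product, or insufficient enantiofacial control.

   Fallback, from 7. Pd(PPh3)4-catalysed Negishi coupling with the Reformatsky reagent BrZnCH2C(O)N(OCH3)CH3 (from 2-bromo-N-methoxy-N-methylacetamide and Zn) gives the Weinreb amide F6. Addition of 8 gives the skipped enone F7. Reduction with (R)-Me-CBS/catecholborane at −78 °C, with the isopropenyl group as the large substituent, returns to the route at 12.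

3. Step 3. What may go wrong: Z→E isomerisation of the β-iodo enal on the Lewis acidic chromium salts, chromium insertion into the C–I bond, or incomplete E selectivity.

   Fallback, from 5. Corey–Fuchs dibromo-olefination (CBr4, PPh3, CH2Cl2, 0 °C) gives the dibromodiene F8. Hirao reduction (diethyl phosphite, Et3N), which removes one bromine to leave the (E)-bromoalkene, returns to the route at 7.

**Further compounds**
F1 | step 6 | (3S,5Z,7E)-8-bromo-2,6-dimethylocta-1,5,7-trien-3-yl acetate | C=C(C)[C@@H](OC(C)=O)C/C=C(C)\C=C\Br
F2 | step 6 | (1S,2S,4S,5S)-5-bromo-4-[(E)-2-bromoethenyl]-2-chloro-2,4-dimethylcyclohexyl acetate | C[C@]1(Cl)C[C@@](C)(/C=C/Br)[C@@H](Br)C[C@@H]1OC(C)=O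
F3 | step 6 | (1S,2S,4S,5S)-5-bromo-4-[(E)-2-bromoethenyl]-2-chloro-2,4-dimethylcyclohexan-1-ol | C[C@]1(Cl)C[C@@](C)(/C=C/Br)[C@@H](Br)C[C@@H]1O
F4 | step 6 | (2S,4S,5S)-5-bromo-4-[(E)-2-bromoethenyl]-2-chloro-2,4-dimethylcyclohexan-1-one | C[C@]1(Cl)C[C@@](C)(/C=C/Br)[C@@H](Br)CC1=O
F5 | step 6 | (1R,2S,4S,5S)-5-bromo-4-[(E)-2-bromoethenyl]-2-chloro-2,4-dimethylcyclohexan-1-ol | C[C@]1(Cl)C[C@@](C)(/C=C/Br)[C@@H](Br)C[C@H]1O
F6 | step 4 | (3Z,5E)-6-bromo-N-methoxy-N,4-dimethylhexa-3,5-dienamide | CON(C)C(=O)C/C=C(C)\C=C\Br
F7 | step 4 | (5Z,7E)-8-bromo-2,6-dimethylocta-1,5,7-trien-3-one | C=C(C)C(=O)C/C=C(C)\C=C\Br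
F8 | step 3 | (3Z)-1,1-dibromo-4-iodo-3-methylbuta-1,3-diene | I/C=C(C)\C=C(Br)Br
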